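**Plan**

Numbering used throughout (bisabolane): carbocycle C1(CH3,O)–C2(OH)–C3–C4–C5(OAc)–C6; side chain C7(CH3)–C8(O)–C9–C10(Br)–C11(CH3)2; O7 is the oxane oxygen, O8 the bridging ether oxygen.
Retrosynthetic cuts, in order: C1–O8 together with C2–OH (key step), C1=C2 (ring-closing metathesis), C11–O7 with C10–Br (bromoetherification), C7–CH3 (Grignard), C4–C5 (aldol), then the butenyl–C7 and C9–C10 bonds (Grignard and cuprate).
Forward order: α-silyloxy ketone from methyl (S)-glycidate, then aldol and methyl addition complete the acyclic chain, then the oxane ring, then the cyclohexene ring, then the oxepane ring, closed last.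
Enabling feature: in 16 the trisubstituted C1=C2 bond lies 1,4 across the cyclohexene from C4, whose oxane substituent carries the C8 hydroxyl. Markovnikov attack of that hydroxyl on the methyl-bearing C1 closes the seven-membered ring C1–O8–C8–C7–C4–C5–C6 and leaves C2 activated for oxygenation.
Stereochemistry: C8 from the chiral pool; C4 and C5 from a substrate-controlled titanium aldol; C7 from a chelation/Felkin–Anh controlled Grignard addition; C10 from a chair bromoetherification; C1 from the tether and C2 from exo-face oxygen capture in the key step.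

Key step: step 12

**Route**

Step 1
Reactants: 1 methyl (2S)-oxirane-2-carboxylate (methyl (S)-glycidate); 2 (2-methylprop-1-en-1-yl)magnesium bromide
Product: 3 methyl (2S)-2-hydroxy-5-methylhex-4-enoate
Conditions: CuI (10 mol %), THF, −40 → −20 °C; aq. NH4Cl
Reagents that add atoms: none
Why: Copper-catalysed Grignard opening of a glycidic ester at the unsubstituted epoxide carbon (SN2) leaves the stereocentre untouched, so the (S) centre of 1 becomes C8.

Step 2
Reactants: 3 methyl (2S)-2-hydroxy-5-methylhex-4-enoate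
Product: 4 methyl (2S)-2-[(tert-butyldimethylsilyl)oxy]-5-methylhex-4-enoate
Conditions: TBSCl, imidazole, DMF, rt
Reagents that add atoms: tert-butyldimethylsilyl chloride, CC(C)(C)[Si](C)(C)Cl
Why: Standard silylation of a secondary alcohol gives a bulky, non-chelating, non-nucleophilic ether, which steps 7 and 9 rely on.

Step 3
Reactants: 4 methyl (2S)-2-[(tert-butyldimethylsilyl)oxy]-5-methylhex-4-enoate
Product: 5 (2S)-2-[(tert-butyldimethylsilyl)oxy]-N-methoxy-N,5-dimethylhex-4-enamide
Conditions: MeNH(OMe)·HCl, iPrMgCl, THF, −20 → 0 °C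
Reagents that add atoms: N,O-dimethylhydroxylamine hydrochloride, CNOC.Cl
Why: Weinreb amide synthesis from the ester with the chloromagnesium amide should proceed without epimerising the α-silyloxy centre.

Step 4
Reactants: 5 (2S)-2-[(tert-butyldimethylsilyl)oxy]-N-methoxy-N,5-dimethylhex-4-enamide; 6 but-3-en-1-ylmagnesium bromide
Product: 7 (6S)-6-[(tert-butyldimethylsilyl)oxy]-9-methyldeca-1,8-dien-5-one
Conditions: THF, 0 °C; aq. NH4Cl
Reagents that add atoms: none
Why: Grignard addition to a Weinreb amide stops at the ketone because the magnesium chelate survives until work-up.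

Step 5
Reactants: 8 3-methylbut-3-en-1-ol
Product: 9 3-methylbut-3-enal
Conditions: Dess–Martin periodinane, NaHCO3, CH2Cl2, 0 °C → rt; used at once as a dried CH2Cl2 solution
Reagents that add atoms: none
Why: Buffered Dess–Martin oxidation of a primary alcohol should give the β,γ-unsaturated aldehyde without isomerisation to the conjugated enal.

Step 6
Reactants: 7 (6S)-6-[(tert-butyldimethylsilyl)oxy]-9-methyldeca-1,8-dien-5-one; 9 3-methylbut-3-enal
Product: 11 (4S,5R,7S)-7-[(tert-butyldimethylsilyl)oxy]-4-hydroxy-2,10-dimethyl-5-(prop-2-en-1-yl)undeca-1,9-dien-6-one, via titanium enolate 10 (not isolated)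
Conditions: TiCl4, iPr2NEt, CH2Cl2, −78 °C; then 9, −78 °C
Reagents that add atoms: titanium tetrachloride, Cl[Ti](Cl)(Cl)Cl (titanium and chlorine stay in 10 only)
Why: Titanium-mediated aldol reaction of an α-silyloxy ketone, in which the Z-enolate in a Zimmerman–Traxler chair gives the C4/C5 syn relationship and the C8 stereocentre should direct the aldehyde to the enolate face that gives the all-syn (C8/C4 syn) adduct, setting C4 (R) and C5 (S).

Step 7
Reactants: 11 (4S,5R,7S)-7-[(tert-butyldimethylsilyl)oxy]-4-hydroxy-2,10-dimethyl-5-(prop-2-en-1-yl)undeca-1,9-dien-6-one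
Product: 12 (4S,5R,6S,7S)-7-[(tert-butyldimethylsilyl)oxy]-2,6,10-trimethyl-5-(prop-2-en-1-yl)undeca-1,9-diene-4,6-diol
Conditions: MeMgBr (4 equiv), Et2O/CH2Cl2, −78 → −40 °C
Reagents that add atoms: methylmagnesium bromide, C[Mg]Br
Why: Grignard addition to a β-hydroxy ketone under 1,3-chelation control (magnesium alkoxide chelate, attack anti to the allyl group on C4), reinforced by Felkin–Anh control from the non-chelating C8 silyloxy group, should set the quaternary C7 as (S).

Step 8
Reactants: 12 (4S,5R,6S,7S)-7-[(tert-butyldimethylsilyl)oxy]-2,6,10-trimethyl-5-(prop-2-en-1-yl)undeca-1,9-diene-4,6-diol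
Product: 13 (4S,5R,6S,7S)-7-[(tert-butyldimethylsilyl)oxy]-6-hydroxy-2,6,10-trimethyl-5-(prop-2-en-1-yl)undeca-1,9-dien-4-yl acetate
Conditions: Ac2O, pyridine, DMAP (cat.), CH2Cl2, 0 °C → rt
Reagents that add atoms: acetic anhydride, CC(=O)OC(C)=O
Why: DMAP-catalysed acetylation should take the secondary C5 alcohol and leave the hindered tertiary C7 alcohol free, which puts the acetate in place while no other secondary hydroxyl exists.

Step 9
Reactants: 13 (4S,5R,6S,7S)-7-[(tert-butyldimethylsilyl)oxy]-6-hydroxy-2,6,10-trimethyl-5-(prop-2-en-1-yl)undeca-1,9-dien-4-yl acetate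
Product: 14 (4S,5R)-5-[(2S,3S,5S)-5-bromo-3-[(tert-butyldimethylsilyl)oxy]-2,6,6-trimethyloxan-2-yl]-2-methylocta-1,7-dien-4-yl acetate
Conditions: NBS (1.05 equiv), (CF3)2CHOH, 4 Å molecular sieves, 0 °C
Reagents that add atoms: N-bromosuccinimide, O=C1CCC(=O)N1Br
Why: Bromoetherification of the most electron-rich (trisubstituted) alkene, 6-endo with Markovnikov opening of the bromonium ion at C11 by the tertiary C7 hydroxyl in the ionising solvent, should pass through a chair with bromine equatorial, the C4 branch equatorial and the C8 silyloxy group axial (gauche to the ring oxygen, not to the C7 methyl), which gives the (10S) bromide.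

Step 10
Reactants: 14 (4S,5R)-5-[(2S,3S,5S)-5-bromo-3-[(tert-butyldimethylsilyl)oxy]-2,6,6-trimethyloxan-2-yl]-2-methylocta-1,7-dien-4-yl acetate
Product: 15 (1S,6R)-6-[(2S,3S,5S)-5-bromo-3-[(tert-butyldimethylsilyl)oxy]-2,6,6-trimethyloxan-2-yl]-3-methylcyclohex-3-en-1-yl acetate
Conditions: second-generation Grubbs catalyst (H2IMes)(PCy3)Cl2Ru=CHPh (5 mol %), CH2Cl2, 40 °C
Reagents that add atoms: none
Why: Ring-closing metathesis of the allyl and methallyl groups should form the trisubstituted cyclohexene with loss of ethene, and it is placed after step 9 so that no second trisubstituted alkene competes for the bromonium source.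

Step 11
Reactants: 15 (1S,6R)-6-[(2S,3S,5S)-5-bromo-3-[(tert-butyldimethylsilyl)oxy]-2,6,6-trimethyloxan-2-yl]-3-methylcyclohex-3-en-1-yl acetate
Product: 16 (1S,6R)-6-[(2S,3S,5S)-5-bromo-3-hydroxy-2,6,6-trimethyloxan-2-yl]-3-methylcyclohex-3-en-1-yl acetate
Conditions: Bu4NF, AcOH, THF, rt → 40 °C
Reagents that add atoms: none
Why: Fluoride-mediated desilylation, buffered with acetic acid so that the acetate is neither cleaved nor shifted, frees the C8 hydroxyl.

Step 12
Reactants: 16 (1S,6R)-6-[(2S,3S,5S)-5-bromo-3-hydroxy-2,6,6-trimethyloxan-2-yl]-3-methylcyclohex-3-en-1-yl acetate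
Product: 18 (1R,2R,4R,5S,7S,8S,10S)-10-bromo-2-hydroxy-1,8:7,11-diepoxybisabolan-5-yl acetate (CNP0247588.2), via organomercurial 17 (not isolated)
Conditions: Hg(OCOCF3)2, CH2Cl2, −20 → 0 °C; then solvent change to DMF, O2, NaBH4, 0 °C
Reagents that add atoms: dioxygen, O=O; mercury bis(trifluoroacetate), FC(F)(F)C(=O)O[Hg]OC(=O)C(F)(F)F (mercury and trifluoroacetate stay in 17 only)
Why: Divalent mercury adds reversibly to the C1=C2 bond, the C8 hydroxyl opens the mercurinium ion at the methyl-bearing C1 (Markovnikov, anti), and NaBH4 under O2 then turns the C2–Hg bond into a C2 radical that captures oxygen and is reduced to the alcohol; the closest known reactions are the intramolecular alkoxymercuration of α-terpineol to the 1,8-cineole skeleton and borohydride/oxygen oxidative demercuration. The oxepane C1–O8–C8–C7–C4–C5–C6 closes in a 7-exo-trig mode across the 1,4-positions of the cyclohexene through a boat conformer. C1 is fixed by the tether, since the hydroxyl can reach C1 only from the face bearing the C4 side chain, so mercury sits on the opposite, less hindered face. C2 should be set by oxygen capture of the bicyclic radical on the face syn to the two-carbon C5–C6 bridge, away from the three-atom O8–C8–C7 bridge. The step needs Markovnikov regioselectivity, which the tertiary C1 secures because the alternative would put mercury on a tertiary carbon. It also needs the C5 acetate not to divert C1: capture by the acetate carbonyl gives only a cationic adduct that reverts, whereas the ether is neutral and should accumulate.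

**Compound list**

1 | methyl (2S)-oxirane-2-carboxylate | COC(=O)[C@@H]1CO1 | starting material
2 | (2-methylprop-1-en-1-yl)magnesium bromide | CC(C)=C[Mg]Br | starting material
3 | methyl (2S)-2-hydroxy-5-methylhex-4-enoate | COC(=O)[C@H](CC=C(C)C)O | intermediate
4 | methyl (2S)-2-[(tert-butyldimethylsilyl)oxy]-5-methylhex-4-enoate | COC(=O)[C@H](CC=C(C)C)O[Si](C)(C)C(C)(C)C | intermediate
5 | (2S)-2-[(tert-butyldimethylsilyl)oxy]-N-methoxy-N,5-dimethylhex-4-enamide | CON(C)C(=O)[C@H](CC=C(C)C)O[Si](C)(C)C(C)(C)C | intermediate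
6 | but-3-en-1-ylmagnesium bromide | C=CCC[Mg]Br | starting material
7 | (6S)-6-[(tert-butyldimethylsilyl)oxy]-9-methyldeca-1,8-dien-5-one | C=CCCC(=O)[C@H](CC=C(C)C)O[Si](C)(C)C(C)(C)C | intermediate
8 | 3-methylbut-3-en-1-ol | CC(=C)CCO | starting material
9 | 3-methylbut-3-enal | CC(=C)CC=O | intermediate
10 | trichloro{[(4Z,6S)-6-[(tert-butyldimethylsilyl)oxy]-9-methyldeca-1,4,8-trien-5-yl]oxy}titanium | C=CC/C=C(\O[Ti](Cl)(Cl)Cl)[C@H](CC=C(C)C)O[Si](C)(C)C(C)(C)C | intermediate
11 | (4S,5R,7S)-7-[(tert-butyldimethylsilyl)oxy]-4-hydroxy-2,10-dimethyl-5-(prop-2-en-1-yl)undeca-1,9-dien-6-one | O[C@@H](CC(C)=C)[C@@H](CC=C)C(=O)[C@H](CC=C(C)C)O[Si](C)(C)C(C)(C)C | intermediate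
12 | (4S,5R,6S,7S)-7-[(tert-butyldimethylsilyl)oxy]-2,6,10-trimethyl-5-(prop-2-en-1-yl)undeca-1,9-diene-4,6-diol | O[C@@H](CC(C)=C)[C@@H](CC=C)[C@](C)(O)[C@H](CC=C(C)C)O[Si](C)(C)C(C)(C)C | intermediate
13 | (4S,5R,6S,7S)-7-[(tert-butyldimethylsilyl)oxy]-6-hydroxy-2,6,10-trimethyl-5-(prop-2-en-1-yl)undeca-1,9-dien-4-yl acetate | CC(=O)O[C@@H](CC(C)=C)[C@@H](CC=C)[C@](C)(O)[C@H](CC=C(C)C)O[Si](C)(C)C(C)(C)C | intermediate
14 | (4S,5R)-5-[(2S,3S,5S)-5-bromo-3-[(tert-butyldimethylsilyl)oxy]-2,6,6-trimethyloxan-2-yl]-2-methylocta-1,7-dien-4-yl acetate | CC(=O)O[C@@H](CC(C)=C)[C@@H](CC=C)[C@]1(C)OC(C)(C)[C@@H](Br)C[C@@H]1O[Si](C)(C)C(C)(C)C | intermediate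
15 | (1S,6R)-6-[(2S,3S,5S)-5-bromo-3-[(tert-butyldimethylsilyl)oxy]-2,6,6-trimethyloxan-2-yl]-3-methylcyclohex-3-en-1-yl acetate | CC(=O)O[C@H]1CC(C)=CC[C@H]1[C@]2(C)OC(C)(C)[C@@H](Br)C[C@@H]2O[Si](C)(C)C(C)(C)C | intermediate
16 | (1S,6R)-6-[(2S,3S,5S)-5-bromo-3-hydroxy-2,6,6-trimethyloxan-2-yl]-3-methylcyclohex-3-en-1-yl acetate | CC(=O)O[C@H]1CC(C)=CC[C@H]1[C@]2(C)OC(C)(C)[C@@H](Br)C[C@@H]2O | intermediate
17 | [(1R,2R,4R,5S,7S,8S,10S)-5-acetoxy-10-bromo-1,8:7,11-diepoxybisabolan-2-yl]mercury trifluoroacetate | CC(=O)O[C@H]1C[C@@]2(C)O[C@H]3C[C@H](Br)C(C)(C)O[C@@]3(C)[C@@H]1C[C@H]2[Hg]OC(=O)C(F)(F)F | intermediate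
18 | (1R,2R,4R,5S,7S,8S,10S)-10-bromo-2-hydroxy-1,8:7,11-diepoxybisabolan-5-yl acetate (2-oxabicyclo[3.2.2]nonane fused to a bromo-oxane) | CC(=O)O[C@H]1C[C@@]2(C)O[C@H]3C[C@H](Br)C(C)(C)O[C@@]3(C)[C@@H]1C[C@H]2O | target

**Totals**

Total steps: 12. Longest linear sequence: 11 steps (steps 1–4 and 6–12; step 5 prepares aldehyde 9 separately).

**Steps most likely to fail**

1. Step 12. The bridging alkoxymercuration may stall or revert, because closure of the seven-membered ether needs the boat conformer. In the second stage the C2 radical may be reduced before it captures oxygen, or may take up oxygen with poor facial selectivity. The fallback sets out from 16 and comes back at 18; it installs the C2 oxygen stereospecifically before ring closure. Epoxidation of 16 with mCPBA/NaHCO3 on the face anti to the cis C4 and C5 substituents should give the anti epoxide F1. Cp2TiCl (trivalent titanium, made from Cp2TiCl2 and Mn) should open F1 homolytically at the tertiary carbon, and β-hydride elimination should give the exocyclic allylic alcohol F2 with the C2 hydroxyl in place. Hg(OCOCF3)2 should then close the ether at C1 of the 1,1-disubstituted alkene to give the primary organomercurial F3, and NaBH4/NaOH replaces mercury by hydrogen to give 18.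

2. Step 9. Bromonium formation may show poor facial selectivity relative to C7/C8 (giving C10 epimers), 5-exo closure to a tetrahydrofuran with a tertiary bromide may compete, and the 1,1-disubstituted alkene may also be attacked. The fallback sets out from 13 and comes back at 14; it delivers bromide as a nucleophile to a centre fixed by reagent control. Shi epoxidation of the trisubstituted alkene, with the enantiomer of the fructose-derived ketone that delivers the (S)-epoxide, should give the epoxy alcohol F4. CSA-catalysed 5-exo opening by the C7 hydroxyl, with inversion at C10, should give the tetrahydrofuranyl carbinol F5. Mesylation of the tertiary alcohol (MsCl, Et3N) in the presence of Bu4NBr should trigger ionisation assisted by the ring oxygen, and bromide should open the bicyclic oxonium ion at C10 with a second inversion (ring expansion) to give 14.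

3. Step 6. The C8 stereocentre may not discriminate the enolate faces well enough, TiCl4 may isomerise 9 to the conjugated enal, and retro-aldol loss may occur on work-up. The fallback sets out from 7 and comes back at 11; it replaces the Lewis-acidic titanium enolate by a neutral boron enolate. Bu2BOTf/iPr2NEt should convert 7 into the Z dibutylboron enolate F6, which should react with 9 through a closed six-membered transition state without any free Lewis acid, and buffered H2O2 work-up should give 11.

**Further compounds**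

F1 | step 12 | (1S,3S,4R,6R)-4-[(2S,3S,5S)-5-bromo-3-hydroxy-2,6,6-trimethyloxan-2-yl]-1-methyl-7-oxabicyclo[4.1.0]heptan-3-yl acetate | CC(=O)O[C@H]1C[C@]2(C)O[C@@H]2C[C@H]1[C@]3(C)OC(C)(C)[C@@H](Br)C[C@@H]3O
F2 | step 12 | (1S,4R,6R)-6-[(2S,3S,5S)-5-bromo-3-hydroxy-2,6,6-trimethyloxan-2-yl]-4-hydroxy-3-methylidenecyclohexyl acetate | CC(=O)O[C@H]1CC(=C)[C@H](O)C[C@H]1[C@]2(C)OC(C)(C)[C@@H](Br)C[C@@H]2O
F3 | step 12 | analogue of 18 with CH2HgOCOCF3 in place of the C1 methyl group | CC(=O)O[C@H]1C[C@@]2(C[Hg]OC(=O)C(F)(F)F)O[C@H]3C[C@H](Br)C(C)(C)O[C@@]3(C)[C@@H]1C[C@H]2O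
F4 | step 9 | (4S,5R,6S,7S)-7-[(tert-butyldimethylsilyl)oxy]-8-[(2S)-3,3-dimethyloxiran-2-yl]-6-hydroxy-2,6-dimethyl-5-(prop-2-en-1-yl)oct-1-en-4-yl acetate | CC(=O)O[C@@H](CC(C)=C)[C@@H](CC=C)[C@](C)(O)[C@H](C[C@@H]1OC1(C)C)O[Si](C)(C)C(C)(C)C
F5 | step 9 | (4S,5R)-5-[(2S,3S,5R)-3-[(tert-butyldimethylsilyl)oxy]-5-(2-hydroxypropan-2-yl)-2-methyloxolan-2-yl]-2-methylocta-1,7-dien-4-yl acetate | CC(=O)O[C@@H](CC(C)=C)[C@@H](CC=C)[C@]1(C)O[C@@H](C(C)(C)O)C[C@@H]1O[Si](C)(C)C(C)(C)C
F6 | step 6 | dibutyl{[(4Z,6S)-6-[(tert-butyldimethylsilyl)oxy]-9-methyldeca-1,4,8-trien-5-yl]oxy}borane | C=CC/C=C(\OB(CCCC)CCCC)[C@H](CC=C(C)C)O[Si](C)(C)C(C)(C)C
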